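## The problem

Target **26** is a 7-oxabicyclo[4.1.0]hept-3-en-2-one: one six-membered carbocycle (ring carbons C1–C6, C1 the ketone) fused to an oxirane across C5–C6, with every ring carbon functionalised. C2 carries an (E)-hept-1-enyl chain (C1'=C2'), C3 a hydroxymethyl group, C4 a secondary hydroxyl, and the quaternary oxirane carbon C6 an (E)-2-methylbut-2-enoic acid chain. Three contiguous stereocentres (C4, C5, C6) are needed as one enantiomer; C5 and C6 are tied together by the cis-fused oxirane, and the C4 hydroxyl lies anti to the oxirane oxygen. A hydroxyl-directed epoxidation of a cyclohexenol would give the syn relation, whereas the same reaction on an open-chain (Z)-allylic alcohol gives the required one under allylic 1,3-strain. C4 can therefore control C5 and C6 only while the chain is open, and C4 is the one centre that needs an external source of chirality. The finished molecule is fragile: the α,β-epoxy ketone and the γ-hydroxy enone do not tolerate base (oxirane opening, elimination towards an arene), and the cross-conjugated dienone is a Michael acceptor. The ketone should therefore appear late and the acid be freed before it. The enabling feature is that the ring alkene C2=C3 and the exocyclic alkene C1'=C2' on C2 form a 1,3-diene. That is the product pattern of an enyne metathesis between an alkyne on C1 and a methylidene on C3, and the cis-oxirane holds the C1 and C4 arms on the same side.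

## Retrosynthesis

**26 ⇒ 22 (no skeletal bond cut).** The acid, the C1 ketone and the two hydroxyls are unmasked in the order **22** → **23** (ester to acid) → **24** (C1 silyl ether off) → **25** (C1 oxidised) → **26** (TBS ethers off). Hydrolysing last would expose the epoxy enone to hot tin hydroxide, and oxidising C1 earlier would send an enone through two metathesis steps. The forward sequence asks for cleavage of one secondary TES ether beside two TBS ethers.

**22 ⇒ 20 + 21 (cut C1'=C2').** The heptenyl chain is cut at its double bond to the vinyl diene **20** and hept-1-ene **21**. A terminal alkyne in an enyne metathesis can only deliver a vinyl group, and an internal alkyne would give a branched exocyclic alkene, so the five extra carbons are best added afterwards by cross-metathesis. The forward step must give the E alkene and leave the tetrasubstituted ring alkene and the enoate alone.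

**20 ⇒ 19 (cut C2=C3 and the vinyl C=C; key step).** Retro-enyne metathesis opens the carbocycle to the acyclic epoxy enyne **19**, with an ethynyl group on C1 and a methylidene on C3. Cutting C1–C2 or C3–C4 instead would need a preformed tetrasubstituted alkene. Cutting C2=C3 by alkene–alkene metathesis would leave C2 unsubstituted. In **19** all three stereocentres sit in an open chain where they can be set by acyclic control. The forward reaction must be chemoselective and close the six-membered ring in the exo mode.

**19 ⇒ 16 + 17 (cut C1–C2).** The propargylic silyl ether **19** comes from the carbinol **18**, made from the α-quaternary epoxy aldehyde **16** and ethynylmagnesium bromide **17**. The C1 configuration is irrelevant because C1 becomes the ketone. Bringing the alkyne in before the epoxidation would place a second stereocentre next to the alkene that C4 has to control.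

**16 ⇒ 13 (cut the two oxirane C–O bonds).** Aldehyde **16** is traced through the silyl ethers **15** and **14** to the (Z)-configured bis-allylic alcohol **13**. The oxirane is introduced by C4-hydroxyl-directed peracid epoxidation, which gives the threo epoxy alcohol, that is, the anti relation of the ring. The forward step must choose the trisubstituted C5=C6 alkene over the 1,1-disubstituted C3 alkene.

**13 ⇒ 10 + 3 (cut C4–C5).** The carbinol carbon is disconnected from the alkenyl carbon: (Z)-alkenyl iodide **10** adds to enal **3** under chromium/nickel mediation to give racemic **11**. Oxidation to dienone **12** and catalyst-controlled reduction then set C4 in **13**. The cut is convergent, joins two fragments of similar size, and keeps the ester and silyl ethers intact.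

**10 ⇒ 7 + 8 (cut the enoate C=C).** The trisubstituted E enoate of **10** (via alcohol **9**) is made by cross-metathesis of the allyl group of **7** with methyl methacrylate **8**. This is shorter and more E-selective than alkylation with a γ-bromo tiglate.

**7 ⇒ 4 + 5 (cut the allyl–C6 bond and C5–I).** Iodide **7** arises in one operation from propargyl alcohol **4** and allylmagnesium bromide **5** by hydroxyl-directed anti carbomagnesiation and iodinolysis. This fixes the Z geometry that later places C1 and C4 cis on the oxirane.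

**3 ⇒ 1.** Enal **3** comes from 2-methylidenepropane-1,3-diol **1** by monosilylation (**2**) and allylic oxidation.

## Roads not taken

Alternative 1: Payne shift on an epoxy para-quinol, then enone transposition. No carbon–carbon bond is cut: the C5–C6 oxirane is traced back by a retro-Payne shift to a C4–C5 oxirane beside a C6 tertiary silyl ether, the trans epoxy para-quinol **A1**, whose ring would come from an arene by oxidative dearomatisation. In the forward key step buffered (n-C4H9)4NF frees the C6 alkoxide of **A1**, which attacks C5 from the face opposite the old oxirane and gives **A2**, with the new oxirane and the C4 hydroxyl anti by necessity.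
- Merits: no ring-forming step, a stereospecific key step, and the shortest path to an oxygenated six-membered ring. In step count up to the ring this road is better than the chosen plan.
- Weak points: **A2** has its ketone at C3 and no hydroxymethyl carbon. A hydroxymethyl anion equivalent must be added to C3 and the tertiary allylic alcohol transposed oxidatively (pyridinium chlorochromate (C5H5NH)[CrO3Cl], hexavalent chromium) to C1, on a substrate with an oxirane and a diene along which the transposition can also run.
- In **A2**, C4 is α to a ketone and flanked by an alkoxide under basic fluoride, which invites epimerisation and aromatisation.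
- The C6 configuration of **A1** would be set in a dearomatisation for which no dependable catalyst control exists.
- Against the shorter start, the chosen plan has every carbon in place when the ring closes, derives all three centres from one catalyst-controlled reduction and one substrate-directed epoxidation, and never exposes an epoxy ketone to base.

Alternative 2: Desymmetrising nickel [4+2] of a cyclobutanone with the enyne. The cut is C3–C4 and C1–C2: the prochiral cyclobutanone **A3** and the enyne silyl ether **A4** would combine under Ni(cod)2 (bis(1,5-cyclooctadiene)nickel, zerovalent nickel) with a chiral phosphoramidite. Oxidative cyclisation and β-carbon elimination would give the cyclohexenone **A5** with C2, C3 and the quaternary C6 in place.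
- Merits: the most convergent of the four plans; it sets C6 catalytically and installs the heptenyl diene and the C3 side chain in the ring-forming step. In convergence it is better than the chosen plan.
- Weak points: **A5** has its ketone at C4 and methylene groups at C1 and C5. C4 must be reduced with control, C1 oxidised to the ketone, C5 oxidised and closed onto the C6 oxygen as the oxirane, and the acetal turned into the enoate; each of these is a separate selectivity problem on a sensitive dienone.
- The intermolecular, enantiotopos-selective C–C activation with an unsymmetrical conjugated enyne has to control regiochemistry and enantioselectivity at once, at the edge of what this reaction type has shown.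
- Against its convergence, the chosen plan closes the ring with all oxygen functions and all three stereocentres already in place.

Alternative 3: Chromium-mediated alkenyl iodide–aldehyde ring closure at C3–C4. The cut is the C3–C4 bond: the acyclic epoxy aldehyde **A6**, with a tetrasubstituted C3 iodoalkene and the complete diene, would be closed by CrCl2 (chromium dichloride, divalent chromium) with catalytic NiCl2 (nickel dichloride, divalent nickel) to the epoxy cyclohexenol **A7**. The step forms the ring and the C4 carbinol together.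
- Merits: mild and tolerant of oxirane and ester; no late cross-metathesis is needed; the C4 hydroxyl emerges free and already differentiated from the C1 silyl ether. In these respects it is as good as or better than the chosen plan.
- Weak points: C4 is created in the cyclisation and its configuration relative to the oxirane rests on the untested facial preference of a cyclic transition state.
- **A6** needs a stereodefined tetrasubstituted iodo diene (iodine cis to C1), which costs several steps.
- **A6** also carries an α,β-epoxy aldehyde with an α-hydrogen at C5, which is prone to epimerisation and opening.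
- Against these, the chosen plan sets C4 by catalyst control in a simple chain, lets C4 set C5 and C6 by a predictable directed epoxidation, and uses an epoxy aldehyde without α-hydrogen.

Key step: step 14

Assumption: the C1 carbinol formed in step 12 is expected as a mixture of epimers that is carried on unseparated and converges in step 18; compounds 18–20 and 22–24 are named and drawn as one epimer.

Abbreviations: TBS = tert-butyldimethylsilyl, TES = triethylsilyl.

Step 1
Reactants: 1 2-methylidenepropane-1,3-diol
Product: 2 2-(TBS-oxymethyl)prop-2-en-1-ol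
Conditions: NaH (1.0 equiv), THF, 0 °C; TBSCl (1.0 equiv), rt
Reagents that add atoms: tert-butyldimethylsilyl chloride, CC(C)(C)[Si](C)(C)Cl
Why: Monosilylation of a symmetrical diol through its monosodium alkoxide (O-silylation); the TBS ether carries the C3 hydroxymethyl oxygen to the last step.

Step 2
Reactants: 2 2-(TBS-oxymethyl)prop-2-en-1-ol
Product: 3 2-(TBS-oxymethyl)prop-2-enal
Conditions: MnO2 (10 equiv), CH2Cl2, rt
Reagents that add atoms: none
Why: MnO2 oxidises the allylic alcohol to the enal without over-oxidation; the silyl ether and the 1,1-disubstituted alkene are untouched.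

Step 3
Reactants: 4 prop-2-yn-1-ol; 5 allylmagnesium bromide CH2=CHCH2MgBr
Product: 7 (2Z)-2-(iodomethylidene)pent-4-en-1-ol, via cyclic alkenylmagnesium alkoxide 6 (not isolated)
Conditions: 5 (2.5 equiv), CuI (10 mol %), Et2O, 0 °C to rt; then I2, THF, −78 to 0 °C
Reagents that add atoms: iodine, II
Why: Hydroxyl-directed anti carbomagnesiation of the propargylic alkoxide puts allyl on the internal alkyne carbon and magnesium on the terminal carbon in a five-membered chelate cis to CH2O. Iodinolysis with retention gives the Z iodide, which later places C1 and C4 cis on the oxirane.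

Step 4
Reactants: 7 (2Z)-2-(iodomethylidene)pent-4-en-1-ol; 8 methyl methacrylate
Product: 9 methyl (2E,5Z)-5-(hydroxymethyl)-6-iodo-2-methylhexa-2,5-dienoate
Conditions: (H2IMes)Cl2Ru=CH(2-i-PrOC6H4) (second-generation Hoveyda–Grubbs catalyst, 5 mol %), 8 (10 equiv), CH2Cl2, 40 °C
Reagents that add atoms: none
Why: Cross-metathesis of a terminal alkene with methyl methacrylate gives the trisubstituted E enoate under thermodynamic control. The trisubstituted iodoalkene and the free hydroxyl do not take part.

Step 5
Reactants: 9 methyl (2E,5Z)-5-(hydroxymethyl)-6-iodo-2-methylhexa-2,5-dienoate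
Product: 10 methyl (2E,5Z)-6-iodo-2-methyl-5-(TES-oxymethyl)hexa-2,5-dienoate
Conditions: TESCl (1.2 equiv), imidazole (2 equiv), CH2Cl2, 0 °C
Reagents that add atoms: chlorotriethylsilane, CC[Si](Cl)(CC)CC
Why: Standard silylation without strong base, which the skipped dienoate would not tolerate. The primary TES ether masks C1 and can later be oxidised directly to the aldehyde beside TBS ethers.

Step 6
Reactants: 10 methyl (2E,5Z)-6-iodo-2-methyl-5-(TES-oxymethyl)hexa-2,5-dienoate; 3 2-(TBS-oxymethyl)prop-2-enal
Product: 11 methyl (2E,5Z,7RS)-8-(TBS-oxymethyl)-7-hydroxy-2-methyl-5-(TES-oxymethyl)nona-2,5,8-trienoate (racemic at C7, the later C4)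
Conditions: CrCl2 (4 equiv), NiCl2 (2 mol %), DMSO/THF, rt
Reagents that add atoms: none
Why: Nozaki–Hiyama–Kishi coupling: nickel inserts into the C–I bond, the alkenyl group passes to chromium with retention of geometry and adds 1,2 to the enal. Ester and silyl ethers are tolerated; the carbinol is racemic at this stage.

Step 7
Reactants: 11 racemic bis-allylic alcohol
Product: 12 methyl (2E,5Z)-8-(TBS-oxymethyl)-2-methyl-7-oxo-5-(TES-oxymethyl)nona-2,5,8-trienoate
Conditions: Dess–Martin periodinane (1.3 equiv), NaHCO3, CH2Cl2, 0 °C; used at once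
Reagents that add atoms: none
Why: Dess–Martin oxidation of a bis-allylic alcohol under buffered, base-free conditions, chosen to avoid isomerisation of the Z enone and of the skipped dienoate.

Step 8
Reactants: 12 cross-conjugated dienone
Product: 13 methyl (2E,5Z,7S)-8-(TBS-oxymethyl)-7-hydroxy-2-methyl-5-(TES-oxymethyl)nona-2,5,8-trienoate
Conditions: (R)-2-methyl-CBS-oxazaborolidine [(3aR)-1-methyl-3,3-diphenyltetrahydro-1H,3H-pyrrolo[1,2-c][1,3,2]oxazaborole] (0.5 equiv), catecholborane (2 equiv), toluene, −78 °C
Reagents that add atoms: none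
Why: Corey–Bakshi–Shibata reduction of an enone is 1,2-selective, and catecholborane at −78 °C does not hydroborate the alkenes. With the α-branched 2-(silyloxymethyl)vinyl group taken as the larger ketone substituent, the (R)-catalyst should deliver hydride to the face that gives the 7S carbinol (C4 of the target).

Step 9
Reactants: 13 (7S)-bis-allylic alcohol
Product: 14 methyl (2E)-4-[(2R,3S)-3-[(1R)-1-hydroxy-2-(TBS-oxymethyl)prop-2-en-1-yl]-2-(TES-oxymethyl)oxiran-2-yl]-2-methylbut-2-enoate
Conditions: mCPBA (1.1 equiv), NaHCO3, CH2Cl2, −20 to 0 °C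
Reagents that add atoms: 3-chloroperoxybenzoic acid, OOC(=O)c1cccc(Cl)c1
Why: Hydroxyl-directed peracid epoxidation; the trisubstituted C5=C6 alkene is more nucleophilic than the 1,1-disubstituted alkene and the enoate. Allylic 1,3-strain with the cis CH2OTES group puts the C4 hydrogen in the alkene plane, so the hydroxyl delivers oxygen to one face and gives the threo epoxy alcohol (anti in the later ring); this sets C5 and C6 from C4.

Step 10
Reactants: 14 threo epoxy alcohol
Product: 15 methyl (2E)-4-[(2R,3S)-3-[(1R)-1-(TBS-oxy)-2-(TBS-oxymethyl)prop-2-en-1-yl]-2-(TES-oxymethyl)oxiran-2-yl]-2-methylbut-2-enoate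
Conditions: TBSOTf (1.3 equiv), 2,6-lutidine (2.5 equiv), CH2Cl2, −78 °C
Reagents that add atoms: tert-butyldimethylsilyl triflate, CC(C)(C)[Si](C)(C)OS(=O)(=O)C(F)(F)F
Why: Silyl triflate silylation of a hindered secondary alcohol at low temperature. The C4 oxygen must be capped before C1 becomes an aldehyde, otherwise a five-membered lactol forms across the cis-oxirane.

Step 11
Reactants: 15 fully silylated epoxide
Product: 16 methyl (2E)-4-[(2S,3S)-3-[(1R)-1-(TBS-oxy)-2-(TBS-oxymethyl)prop-2-en-1-yl]-2-formyloxiran-2-yl]-2-methylbut-2-enoate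
Conditions: (COCl)2 (5 equiv), DMSO (10 equiv), CH2Cl2, −78 to −40 °C; then Et3N, −78 to 0 °C
Reagents that add atoms: none
Why: Activated DMSO converts a primary TES ether directly into the aldehyde (Swern oxidation of a triethylsilyl ether) while TBS ethers stay intact. The aldehyde has no α-hydrogen, so the base cannot epimerise it.

Step 12
Reactants: 16 epoxy aldehyde; 17 ethynylmagnesium bromide HC≡CMgBr
Product: 18 methyl (2E)-4-[(2R,3S)-3-[(1R)-1-(TBS-oxy)-2-(TBS-oxymethyl)prop-2-en-1-yl]-2-[(1R)-1-hydroxyprop-2-yn-1-yl]oxiran-2-yl]-2-methylbut-2-enoate (C1 epimers, one named)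
Conditions: 17 (2 equiv), THF, −78 to −40 °C
Reagents that add atoms: none
Why: Grignard 1,2-addition to the aldehyde; the conjugated, hindered methyl ester does not react at this temperature. The new carbinol centre need not be controlled because it is oxidised in step 18.

Step 13
Reactants: 18 propargylic alcohol
Product: 19 methyl (2E)-4-[(2S,3S)-3-[(1R)-1-(TBS-oxy)-2-(TBS-oxymethyl)prop-2-en-1-yl]-2-[(1R)-1-(TES-oxy)prop-2-yn-1-yl]oxiran-2-yl]-2-methylbut-2-enoate
Conditions: TESOTf (1.5 equiv), 2,6-lutidine (3 equiv), CH2Cl2, −78 °C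
Reagents that add atoms: triethylsilyl triflate, CC[Si](CC)(CC)OS(=O)(=O)C(F)(F)F
Why: Silyl triflate silylation of a hindered secondary alcohol. The propargylic TES ether keeps a free hydroxyl away from the ruthenium catalyst and is the one silyl ether that can later be removed selectively.

Step 14
Reactants: 19 acyclic epoxy enyne
Product: 20 methyl (2E)-4-[(1S,2R,5R,6S)-5-(TBS-oxy)-4-(TBS-oxymethyl)-3-ethenyl-2-(TES-oxy)-7-oxabicyclo[4.1.0]hept-3-en-1-yl]-2-methylbut-2-enoate
Conditions: (H2IMes)(PCy3)Cl2Ru=CHPh (second-generation Grubbs catalyst, 10 mol %), ethylene (1 atm), toluene, 80 °C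
Reagents that add atoms: none
Why: Ring-closing enyne metathesis: the ruthenium methylidene formed from the catalyst and ethylene adds to the terminal alkyne of 19 with ruthenium at C2, and opening of the ruthenacyclobutene gives the vinylcarbene Ru=C2(CH=CH2). This carbene undergoes [2+2] cycloaddition with the C3 methylidene and cycloreversion, which forms C2=C3, closes the carbocycle and returns the methylidene carrier. The closest known reaction type is the ring-closing enyne metathesis of 1,7-enynes with a terminal alkyne to 1-vinylcyclohexenes under ethylene, which also gives tetrasubstituted ring alkenes from 1,1-disubstituted alkenes. The six-membered ring closes in the exo mode (only C2 of the alkyne enters the ring); endo closure would need a seven-membered ring. No stereocentre is formed, and C4, C5, C6 and the C1 carbinol are not touched. The step needs chemoselectivity and exo regioselectivity: the trisubstituted enoate is hindered and electron-poor, the oxirane and silyl ethers are inert to the neutral catalyst, and the cis-oxirane holds the C1 and C4 arms on the same side so that carbene and alkene are close. Ethylene keeps the catalyst as the methylidene and suppresses alkyne oligomerisation.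

Step 15
Reactants: 20 vinyl diene; 21 hept-1-ene
Product: 22 methyl (2E)-4-[(1S,2R,5R,6S)-5-(TBS-oxy)-4-(TBS-oxymethyl)-3-[(1E)-hept-1-en-1-yl]-2-(TES-oxy)-7-oxabicyclo[4.1.0]hept-3-en-1-yl]-2-methylbut-2-enoate
Conditions: (H2IMes)Cl2Ru=CH(2-i-PrOC6H4) (second-generation Hoveyda–Grubbs catalyst, 10 mol %), 21 (10 equiv), CH2Cl2, 40 °C
Reagents that add atoms: none
Why: Cross-metathesis at the terminal alkene of a conjugated diene; the tetrasubstituted ring alkene and the trisubstituted enoate cannot compete. Reversible metathesis should favour the conjugated E alkene.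

Step 16
Reactants: 22 methyl ester
Product: 23 (2E)-4-[(1S,2R,5R,6S)-5-(TBS-oxy)-4-(TBS-oxymethyl)-3-[(1E)-hept-1-en-1-yl]-2-(TES-oxy)-7-oxabicyclo[4.1.0]hept-3-en-1-yl]-2-methylbut-2-enoic acid
Conditions: Me3SnOH (10 equiv), ClCH2CH2Cl, 80 °C; aqueous KHSO4 work-up
Reagents that add atoms: trimethyltin hydroxide, C[Sn](C)(C)O
Why: Trimethyltin hydroxide cleaves methyl esters under nearly neutral conditions that spare silyl ethers and oxiranes. It is done here, before the ketone exists, so that no epoxy enone is heated with a hydroxide source.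

Step 17
Reactants: 23 acid with C1 TES ether
Product: 24 (2E)-4-[(1R,2R,5R,6S)-5-(TBS-oxy)-4-(TBS-oxymethyl)-3-[(1E)-hept-1-en-1-yl]-2-hydroxy-7-oxabicyclo[4.1.0]hept-3-en-1-yl]-2-methylbut-2-enoic acid
Conditions: pyridinium p-toluenesulfonate (0.2 equiv), MeOH/CH2Cl2 1:3, 0 °C
Reagents that add atoms: none
Why: Acid-catalysed methanolysis removes a TES ether much faster than a TBS ether, so the C1 hydroxyl alone is freed. The adjacent oxirane carbon disfavours ionisation at C1.

Step 18
Reactants: 24 C1 carbinol
Product: 25 (2E)-4-[(1S,5R,6S)-5-(TBS-oxy)-4-(TBS-oxymethyl)-3-[(1E)-hept-1-en-1-yl]-2-oxo-7-oxabicyclo[4.1.0]hept-3-en-1-yl]-2-methylbut-2-enoic acid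
Conditions: Dess–Martin periodinane (1.5 equiv), pyridine, CH2Cl2, 0 °C to rt
Reagents that add atoms: none
Why: Dess–Martin oxidation of the allylic alcohol gives the epoxy dienone under non-basic conditions; both C1 epimers converge here. The free acid and the silyl ethers are compatible.

Step 19
Reactants: 25 bis-TBS epoxy dienone acid
Product: 26 (2E)-4-[(1S,5R,6S)-3-[(1E)-hept-1-en-1-yl]-5-hydroxy-4-(hydroxymethyl)-2-oxo-7-oxabicyclo[4.1.0]hept-3-en-1-yl]-2-methylbut-2-enoic acid (target)
Conditions: HF·pyridine (excess), THF, 0 °C to rt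
Reagents that add atoms: none
Why: Acidic fluoride removes the primary and the secondary TBS ether without base, which the epoxy enone would not tolerate. No stereocentre is affected.

Compound list

1 | 2-methylidenepropane-1,3-diol | C=C(CO)CO | starting material
2 | 2-(TBS-oxymethyl)prop-2-en-1-ol | C=C(CO)CO[Si](C)(C)C(C)(C)C | intermediate
3 | 2-(TBS-oxymethyl)prop-2-enal | C=C(C=O)CO[Si](C)(C)C(C)(C)C | intermediate
4 | prop-2-yn-1-ol | C#CCO | starting material
5 | allylmagnesium bromide | C=CC[Mg]Br | starting material
6 | cyclic alkenylmagnesium alkoxide (4-allyl-2,5-dihydro-1,2-oxamagnesole) | C=CCC1=C[Mg]OC1 | intermediate (not isolated)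
7 | (2Z)-2-(iodomethylidene)pent-4-en-1-ol | OC/C(CC=C)=C\I | intermediate
8 | methyl methacrylate | C=C(C)C(=O)OC | starting material
9 | methyl (2E,5Z)-5-(hydroxymethyl)-6-iodo-2-methylhexa-2,5-dienoate | I/C=C(\CO)C/C=C(\C)C(=O)OC | intermediate
10 | methyl (2E,5Z)-6-iodo-2-methyl-5-(TES-oxymethyl)hexa-2,5-dienoate | I/C=C(\CO[Si](CC)(CC)CC)C/C=C(\C)C(=O)OC | intermediate
11 | methyl (2E,5Z,7RS)-8-(TBS-oxymethyl)-7-hydroxy-2-methyl-5-(TES-oxymethyl)nona-2,5,8-trienoate (racemic) | C=C(CO[Si](C)(C)C(C)(C)C)C(O)/C=C(\CO[Si](CC)(CC)CC)C/C=C(\C)C(=O)OC | intermediate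
12 | methyl (2E,5Z)-8-(TBS-oxymethyl)-2-methyl-7-oxo-5-(TES-oxymethyl)nona-2,5,8-trienoate | C=C(CO[Si](C)(C)C(C)(C)C)C(=O)/C=C(\CO[Si](CC)(CC)CC)C/C=C(\C)C(=O)OC | intermediate
13 | methyl (2E,5Z,7S)-8-(TBS-oxymethyl)-7-hydroxy-2-methyl-5-(TES-oxymethyl)nona-2,5,8-trienoate | C=C(CO[Si](C)(C)C(C)(C)C)[C@@H](O)/C=C(\CO[Si](CC)(CC)CC)C/C=C(\C)C(=O)OC | intermediate
14 | methyl (2E)-4-[(2R,3S)-3-[(1R)-1-hydroxy-2-(TBS-oxymethyl)prop-2-en-1-yl]-2-(TES-oxymethyl)oxiran-2-yl]-2-methylbut-2-enoate | CC[Si](CC)(CC)OC[C@@]1(C/C=C(\C)C(=O)OC)O[C@H]1[C@H](O)C(=C)CO[Si](C)(C)C(C)(C)C | intermediate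
15 | methyl (2E)-4-[(2R,3S)-3-[(1R)-1-(TBS-oxy)-2-(TBS-oxymethyl)prop-2-en-1-yl]-2-(TES-oxymethyl)oxiran-2-yl]-2-methylbut-2-enoate | CC[Si](CC)(CC)OC[C@@]1(C/C=C(\C)C(=O)OC)O[C@H]1[C@H](O[Si](C)(C)C(C)(C)C)C(=C)CO[Si](C)(C)C(C)(C)C | intermediate
16 | methyl (2E)-4-[(2S,3S)-3-[(1R)-1-(TBS-oxy)-2-(TBS-oxymethyl)prop-2-en-1-yl]-2-formyloxiran-2-yl]-2-methylbut-2-enoate | O=C[C@@]1(C/C=C(\C)C(=O)OC)O[C@H]1[C@H](O[Si](C)(C)C(C)(C)C)C(=C)CO[Si](C)(C)C(C)(C)C | intermediate
17 | ethynylmagnesium bromide | C#C[Mg]Br | starting material
18 | methyl (2E)-4-[(2R,3S)-3-[(1R)-1-(TBS-oxy)-2-(TBS-oxymethyl)prop-2-en-1-yl]-2-[(1R)-1-hydroxyprop-2-yn-1-yl]oxiran-2-yl]-2-methylbut-2-enoate (C1 epimers, one shown) | C#C[C@@H](O)[C@@]1(C/C=C(\C)C(=O)OC)O[C@H]1[C@H](O[Si](C)(C)C(C)(C)C)C(=C)CO[Si](C)(C)C(C)(C)C | intermediate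
19 | methyl (2E)-4-[(2S,3S)-3-[(1R)-1-(TBS-oxy)-2-(TBS-oxymethyl)prop-2-en-1-yl]-2-[(1R)-1-(TES-oxy)prop-2-yn-1-yl]oxiran-2-yl]-2-methylbut-2-enoate (C1 epimers, one shown) | C#C[C@@H](O[Si](CC)(CC)CC)[C@@]1(C/C=C(\C)C(=O)OC)O[C@H]1[C@H](O[Si](C)(C)C(C)(C)C)C(=C)CO[Si](C)(C)C(C)(C)C | intermediate
20 | methyl (2E)-4-[(1S,2R,5R,6S)-5-(TBS-oxy)-4-(TBS-oxymethyl)-3-ethenyl-2-(TES-oxy)-7-oxabicyclo[4.1.0]hept-3-en-1-yl]-2-methylbut-2-enoate (C2-carbinol epimers, one shown) | C=CC1=C(CO[Si](C)(C)C(C)(C)C)[C@@H](O[Si](C)(C)C(C)(C)C)[C@@H]2O[C@]2(C/C=C(\C)C(=O)OC)[C@@H]1O[Si](CC)(CC)CC | intermediate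
21 | hept-1-ene | C=CCCCCC | starting material
22 | methyl (2E)-4-[(1S,2R,5R,6S)-5-(TBS-oxy)-4-(TBS-oxymethyl)-3-[(1E)-hept-1-en-1-yl]-2-(TES-oxy)-7-oxabicyclo[4.1.0]hept-3-en-1-yl]-2-methylbut-2-enoate | CCCCC/C=C/C1=C(CO[Si](C)(C)C(C)(C)C)[C@@H](O[Si](C)(C)C(C)(C)C)[C@@H]2O[C@]2(C/C=C(\C)C(=O)OC)[C@@H]1O[Si](CC)(CC)CC | intermediate
23 | (2E)-4-[(1S,2R,5R,6S)-5-(TBS-oxy)-4-(TBS-oxymethyl)-3-[(1E)-hept-1-en-1-yl]-2-(TES-oxy)-7-oxabicyclo[4.1.0]hept-3-en-1-yl]-2-methylbut-2-enoic acid | CCCCC/C=C/C1=C(CO[Si](C)(C)C(C)(C)C)[C@@H](O[Si](C)(C)C(C)(C)C)[C@@H]2O[C@]2(C/C=C(\C)C(=O)O)[C@@H]1O[Si](CC)(CC)CC | intermediate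
24 | (2E)-4-[(1R,2R,5R,6S)-5-(TBS-oxy)-4-(TBS-oxymethyl)-3-[(1E)-hept-1-en-1-yl]-2-hydroxy-7-oxabicyclo[4.1.0]hept-3-en-1-yl]-2-methylbut-2-enoic acid | CCCCC/C=C/C1=C(CO[Si](C)(C)C(C)(C)C)[C@@H](O[Si](C)(C)C(C)(C)C)[C@@H]2O[C@]2(C/C=C(\C)C(=O)O)[C@@H]1O | intermediate
25 | (2E)-4-[(1S,5R,6S)-5-(TBS-oxy)-4-(TBS-oxymethyl)-3-[(1E)-hept-1-en-1-yl]-2-oxo-7-oxabicyclo[4.1.0]hept-3-en-1-yl]-2-methylbut-2-enoic acid | CCCCC/C=C/C1=C(CO[Si](C)(C)C(C)(C)C)[C@@H](O[Si](C)(C)C(C)(C)C)[C@@H]2O[C@]2(C/C=C(\C)C(=O)O)C1=O | intermediate
26 | (2E)-4-[(1S,5R,6S)-3-[(1E)-hept-1-en-1-yl]-5-hydroxy-4-(hydroxymethyl)-2-oxo-7-oxabicyclo[4.1.0]hept-3-en-1-yl]-2-methylbut-2-enoic acid | CCCCC/C=C/C1=C(CO)[C@@H](O)[C@@H]2O[C@]2(C/C=C(\C)C(=O)O)C1=O | target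

Total step count: 19. Longest linear sequence: 17 steps (steps 3 to 19, from 4 and 5); aldehyde 3 is made in steps 1 and 2 and enters in step 6.

Steps least certain to work

Step 14 (key step). The most likely failure is interception of the vinylcarbene by ethylene before it reaches the hindered 1,1-disubstituted alkene, which lies next to the C4 silyl ether. The outcome would be cross-enyne metathesis without ring closure, followed by catalyst decay at 80 °C. Fallback: ring closure by alkene–alkene metathesis and a late Suzuki–Miyaura coupling, setting out from aldehyde 16 and returning to the route at 25. Addition of vinylmagnesium bromide CH2=CHMgBr to 16 gives the allylic alcohol F1. Ring-closing metathesis of its vinyl group with the C3 methylidene ((H2IMes)(PCy3)Cl2Ru=CHPh, CH2Cl2, 40 °C; a monosubstituted alkene initiates readily and the free allylic hydroxyl assists) gives the cyclohexenol F2 with C2 unsubstituted. Me3SnOH hydrolysis gives the acid F3, Dess–Martin oxidation the enone F4, and α-iodination (I2, pyridine) the iodoenone F5. Coupling of F5 with commercial (E)-hept-1-enylboronic acid (PdCl2(PhCN)2, AsPh3, Ag2O, THF/H2O) gives 25.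

Step 8. Facial selectivity may be poor or inverted because both ketone substituents are alkenyl: the Z substituent on the C5=C6 side can make that group, not the α-branched one, the effectively larger one. The Z enone may also isomerise before it is reduced. Fallback: catalytic asymmetric Nozaki–Hiyama–Kishi coupling, setting out from iodide 10 and aldehyde 3 and returning at 13, so that 11 and 12 are bypassed. The conditions are catalytic CrCl2 bound to a chiral oxazoline–sulfonamide ligand, catalytic NiCl2, Mn powder as stoichiometric reductant, Cp2ZrCl2 and LiCl in MeCN. The ligand then has to distinguish the two faces of an aldehyde, not two similar alkenyl groups. No new compound is made (F0).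

Step 9. The peracid may also epoxidise the 1,1-disubstituted alkene, which is allylic to the same hydroxyl, and facial control may erode if the hydroxyl delivers less well than expected. Fallback: two-point direction, setting out from 13 and returning at 14. Selective cleavage of the primary TES ether (pyridinium p-toluenesulfonate, MeOH, 0 °C) gives the dienediol F6, whose primary allylic hydroxyl at C1 is a second hydrogen-bond donor that serves only the C5=C6 alkene. mCPBA then gives the epoxy diol F7, with the face still set from C4 by allylic 1,3-strain. Selective silylation of the primary hydroxyl (TESCl, imidazole, −40 °C) gives 14.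

Step 15. Cross-metathesis at a vinyl group flanked by two ring substituents may be slow, hept-1-ene self-metathesis may use up the catalyst, and the new alkene may form with incomplete E selectivity. Fallback: olefination and cross-coupling, setting out from 20 and returning at 22. Lemieux–Johnson cleavage of the terminal vinyl group (OsO4 catalytic, NaIO4, 2,6-lutidine, dioxane/H2O) passes through the glycol F8, which is not isolated, to the enal F9. Takai olefination (CrCl2, CHI3, THF) gives the (E)-iodo diene F10. Negishi coupling with pentylzinc bromide C5H11ZnBr (PdCl2(dppf) catalyst, THF) gives 22 with the E geometry fixed by the olefination.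

Step 16. Hydrolysis of the hindered, conjugated methyl ester may be slow, and prolonged heating may cause loss of the TES ether or opening of the oxirane. Fallback: redox route to the acid, setting out from 22 and returning at 23. i-Bu2AlH (diisobutylaluminium hydride) at −78 °C reduces the ester to the allylic alcohol F11, the only free hydroxyl in the molecule. MnO2 gives the enal F12, and Pinnick oxidation (NaClO2, NaH2PO4, 2-methylbut-2-ene) gives 23.

Further compounds

F1 | step 14 | methyl (2E)-4-[(2R,3S)-3-[(1R)-1-(TBS-oxy)-2-(TBS-oxymethyl)prop-2-en-1-yl]-2-(1-hydroxyprop-2-en-1-yl)oxiran-2-yl]-2-methylbut-2-enoate (carbinol epimers, one shown) | C=C[C@@H](O)[C@@]1(C/C=C(\C)C(=O)OC)O[C@H]1[C@H](O[Si](C)(C)C(C)(C)C)C(=C)CO[Si](C)(C)C(C)(C)C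
F2 | step 14 | methyl (2E)-4-[5-(TBS-oxy)-4-(TBS-oxymethyl)-2-hydroxy-7-oxabicyclo[4.1.0]hept-3-en-1-yl]-2-methylbut-2-enoate (C2 unsubstituted cyclohexenol) | C1=C(CO[Si](C)(C)C(C)(C)C)[C@@H](O[Si](C)(C)C(C)(C)C)[C@@H]2O[C@]2(C/C=C(\C)C(=O)OC)[C@@H]1O
F3 | step 14 | (2E)-4-[5-(TBS-oxy)-4-(TBS-oxymethyl)-2-hydroxy-7-oxabicyclo[4.1.0]hept-3-en-1-yl]-2-methylbut-2-enoic acid | C1=C(CO[Si](C)(C)C(C)(C)C)[C@@H](O[Si](C)(C)C(C)(C)C)[C@@H]2O[C@]2(C/C=C(\C)C(=O)O)[C@@H]1O
F4 | step 14 | (2E)-4-[5-(TBS-oxy)-4-(TBS-oxymethyl)-2-oxo-7-oxabicyclo[4.1.0]hept-3-en-1-yl]-2-methylbut-2-enoic acid | C1=C(CO[Si](C)(C)C(C)(C)C)[C@@H](O[Si](C)(C)C(C)(C)C)[C@@H]2O[C@]2(C/C=C(\C)C(=O)O)C1=O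
F5 | step 14 | (2E)-4-[5-(TBS-oxy)-4-(TBS-oxymethyl)-3-iodo-2-oxo-7-oxabicyclo[4.1.0]hept-3-en-1-yl]-2-methylbut-2-enoic acid | IC1=C(CO[Si](C)(C)C(C)(C)C)[C@@H](O[Si](C)(C)C(C)(C)C)[C@@H]2O[C@]2(C/C=C(\C)C(=O)O)C1=O
F0 | step 8 | none | none
F6 | step 9 | methyl (2E,5Z,7S)-8-(TBS-oxymethyl)-7-hydroxy-5-(hydroxymethyl)-2-methylnona-2,5,8-trienoate | C=C(CO[Si](C)(C)C(C)(C)C)[C@@H](O)/C=C(\CO)C/C=C(\C)C(=O)OC
F7 | step 9 | methyl (2E)-4-[(2R,3S)-3-[(1R)-1-hydroxy-2-(TBS-oxymethyl)prop-2-en-1-yl]-2-(hydroxymethyl)oxiran-2-yl]-2-methylbut-2-enoate | OC[C@@]1(C/C=C(\C)C(=O)OC)O[C@H]1[C@H](O)C(=C)CO[Si](C)(C)C(C)(C)C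
F8 | step 15 | glycol of 20 at the vinyl group (1,2-dihydroxyethyl at C3 of the bicycle, not isolated) | OCC(O)C1=C(CO[Si](C)(C)C(C)(C)C)[C@@H](O[Si](C)(C)C(C)(C)C)[C@@H]2O[C@]2(C/C=C(\C)C(=O)OC)[C@@H]1O[Si](CC)(CC)CC
F9 | step 15 | 3-formyl analogue of 20 (enal) | O=CC1=C(CO[Si](C)(C)C(C)(C)C)[C@@H](O[Si](C)(C)C(C)(C)C)[C@@H]2O[C@]2(C/C=C(\C)C(=O)OC)[C@@H]1O[Si](CC)(CC)CC
F10 | step 15 | 3-[(E)-2-iodoethenyl] analogue of 20 | I/C=C/C1=C(CO[Si](C)(C)C(C)(C)C)[C@@H](O[Si](C)(C)C(C)(C)C)[C@@H]2O[C@]2(C/C=C(\C)C(=O)OC)[C@@H]1O[Si](CC)(CC)CC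
F11 | step 16 | allylic alcohol from reduction of the ester of 22 ((2E)-4-substituted 2-methylbut-2-en-1-ol) | CCCCC/C=C/C1=C(CO[Si](C)(C)C(C)(C)C)[C@@H](O[Si](C)(C)C(C)(C)C)[C@@H]2O[C@]2(C/C=C(\C)CO)[C@@H]1O[Si](CC)(CC)CC
F12 | step 16 | corresponding (2E)-2-methylbut-2-enal | CCCCC/C=C/C1=C(CO[Si](C)(C)C(C)(C)C)[C@@H](O[Si](C)(C)C(C)(C)C)[C@@H]2O[C@]2(C/C=C(\C)C=O)[C@@H]1O[Si](CC)(CC)CC
A1 | alternative 1 | trans epoxy para-quinol triethylsilyl ether (C4–C5 oxirane, C6 silyl ether, C3 ketone) | CCCCC/C=C/C1=C[C@](O[Si](CC)(CC)CC)(C/C=C(\C)C(=O)OC)[C@@H]2O[C@@H]2C1=O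
A2 | alternative 1 | C5–C6 epoxide with anti C4 hydroxyl and C3 ketone | CCCCC/C=C/C1=C[C@@]2(C/C=C(\C)C(=O)OC)O[C@H]2[C@H](O)C1=O
A3 | alternative 2 | 3-(2,2-dimethoxyethyl)-3-(triethylsilyloxy)cyclobutan-1-one | O=C1CC(CC(OC)OC)(O[Si](CC)(CC)CC)C1
A4 | alternative 2 | TBS ether of (E)-dec-4-en-2-yn-1-ol | CCCCC/C=C/C#CCO[Si](C)(C)C(C)(C)C
A5 | alternative 2 | 2-heptenyl-3-(TBS-oxymethyl)cyclohex-2-enone with C6 set | CCCCC/C=C/C1=C(CO[Si](C)(C)C(C)(C)C)C(=O)C[C@@](O[Si](CC)(CC)CC)(CC(OC)OC)C1
A6 | alternative 3 | acyclic epoxy aldehyde with C3 iodoalkene and heptenyl diene | O=C[C@@H]1O[C@]1(C/C=C(\C)C(=O)OC)[C@H](O[Si](CC)(CC)CC)/C(/C=C/CCCCC)=C(\I)CO[Si](C)(C)C(C)(C)C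
A7 | alternative 3 | epoxy cyclohexenol with free C4 hydroxyl and silylated C1 carbinol | CCCCC/C=C/C1=C(CO[Si](C)(C)C(C)(C)C)[C@@H](O)[C@@H]2O[C@]2(C/C=C(\C)C(=O)OC)[C@@H]1O[Si](CC)(CC)CC
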